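**Retrosynthetic overview**
1. Target 11 is an oxolane, O1–C2(3,4-dimethoxyphenyl)–C3(CH2OH)–C4(arylmethyl)–C5, with 2,3-trans and 3,4-cis substituents; the free phenol is released last from benzyl ether 10.
2. Feature used: C3 sits next to a primary carbinol carbon (C3–CH2–OH is a terminal oxirane opened at its inner carbon), the neighbouring C4 carries an arylmethyl group (a reduced styrene terminus), and C4–C5–O1–C2 is the allylic ether of a benzylic carbinol.
3. Key disconnection C3–C4: epoxy cinnamyl ether 8 with Cp2TiCl, by reductive oxirane opening and 5-exo-trig radical closure. The oxolane is the only ring formed, and C3 and C4 are set under control of C2.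
4. 8 comes from O-alkylation of erythro epoxy alcohol 4 (Sharpless kinetic-resolution epoxidation of carbinol 3, made from veratraldehyde 1 and vinylmagnesium bromide 2) with cinnamyl bromide 7 (O-benzylvanillin 5 plus 2 gives 6, then PBr3 with allylic transposition).

Key step: step 6

Remark on the chemistry: the oxirane carbon of 4 and 8 is a sacrificial stereocentre, because step 6 turns it into a planar radical; only the carbinol carbon has to be enantiopure.

**Step 1**
Reactants: 1 3,4-dimethoxybenzaldehyde (veratraldehyde); 2 vinylmagnesium bromide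
Product: 3 rac-1-(3,4-dimethoxyphenyl)prop-2-en-1-ol
Conditions: THF, 0 °C; then sat. aq NH4Cl
Reagents that add atoms: none
Why: Grignard 1,2-addition of the vinyl nucleophile to the aryl aldehyde should give the secondary allylic alcohol, necessarily racemic at this stage.

**Step 2**
Reactants: 3 rac-1-(3,4-dimethoxyphenyl)prop-2-en-1-ol
Product: 4 (R)-(3,4-dimethoxyphenyl)[(2S)-oxiran-2-yl]methanol (erythro)
Conditions: Ti(OiPr)4 (15 mol %), D-(−)-diisopropyl tartrate (18 mol %), tBuOOH (0.45 equiv, anhydrous), 4 Å MS, CH2Cl2, −20 °C
Reagents that add atoms: tert-butyl hydroperoxide, CC(C)(C)OO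
Why: In this Sharpless kinetic-resolution epoxidation the D-(−)-tartrate titanium catalyst should epoxidise the (S)-enantiomer of 3 much faster than the (R)-enantiomer (left behind and separated) and deliver oxygen to the vinyl face that gives the erythro product, which fixes the carbinol centre that becomes C2 of the oxolane (labelled R in 4 only because the oxiranyl carbon now outranks the aryl carbon) and sets the oxirane centre S.

**Step 3**
Reactants: 5 4-benzyloxy-3-methoxybenzaldehyde (O-benzylvanillin); 2 vinylmagnesium bromide
Product: 6 rac-1-(4-benzyloxy-3-methoxyphenyl)prop-2-en-1-ol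
Conditions: THF, 0 °C; then sat. aq NH4Cl
Reagents that add atoms: none
Why: Grignard 1,2-addition as in step 1 should give the 1-arylallyl alcohol, whose carbinol stereocentre is irrelevant because it is erased in step 4.

**Step 4**
Reactants: 6 rac-1-(4-benzyloxy-3-methoxyphenyl)prop-2-en-1-ol
Product: 7 (E)-1-(benzyloxy)-4-(3-bromoprop-1-en-1-yl)-2-methoxybenzene
Conditions: PBr3 (0.4 equiv), Et2O, −10 to 0 °C; used at once without chromatography
Reagents that add atoms: phosphorus tribromide, BrP(Br)Br
Why: Bromination of a 1-arylallyl alcohol with allylic transposition (ionisation of the bromophosphite to the 4-alkoxy-stabilised 1-arylallyl cation or SN2' attack, with bromide captured at the terminal carbon) should give the conjugated cinnamyl bromide, with E geometry under thermodynamic control.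

**Step 5**
Reactants: 4 (R)-(3,4-dimethoxyphenyl)[(2S)-oxiran-2-yl]methanol; 7 (E)-1-(benzyloxy)-4-(3-bromoprop-1-en-1-yl)-2-methoxybenzene
Product: 8 (2S)-2-[(R)-{[(2E)-3-(4-benzyloxy-3-methoxyphenyl)prop-2-en-1-yl]oxy}(3,4-dimethoxyphenyl)methyl]oxirane
Conditions: NaH (1.2 equiv) added last to 4 and freshly made 7 (1.2 equiv), THF/DMF 4:1, −20 to 0 °C
Reagents that add atoms: none
Why: In this Williamson etherification the sodium alkoxide of 4 is formed in the presence of the reactive primary allylic bromide and should be alkylated by SN2 faster than it can undergo Payne migration, so both stereocentres of 4 and the E alkene are carried over unchanged.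

**Step 6**
Reactants: 8 (2S)-2-[(R)-{[(2E)-3-(4-benzyloxy-3-methoxyphenyl)prop-2-en-1-yl]oxy}(3,4-dimethoxyphenyl)methyl]oxirane
Product: 10 [(2S,3R,4R)-4-(4-benzyloxy-3-methoxybenzyl)-2-(3,4-dimethoxyphenyl)oxolan-3-yl]methanol, via titanium-bound cyclised adduct 9 (not isolated)
Conditions: Cp2TiCl2 (2.5 equiv), Zn dust, THF, rt (forms Cp2TiCl); added dropwise to 8 in THF (high dilution), rt; then 1 M aq HCl, 0 °C
Reagents that add atoms: none
Why: Cp2TiCl (trivalent titanium) transfers one electron to the oxirane of 8 and cleaves the C–O bond at the inner carbon, giving the secondary β-titanoxy radical at the future C3 (the oxirane stereocentre is erased), which adds to the proximal cinnamyl carbon to form C3–C4; a second Cp2TiCl captures the resulting benzylic radical as the tetravalent organotitanium 9, and aqueous HCl cleaves its C–Ti and O–Ti bonds to give 10. The closest known reaction type is the titanocene-mediated reductive epoxide opening with radical cyclisation of epoxy allyl ethers to 3-(hydroxymethyl)oxolanes. The oxolane O1–C2–C3–C4–C5 closes in the 5-exo-trig mode through a chair-like transition state, the 6-endo alternative being disfavoured stereoelectronically and by loss of the benzylic radical. C3 is controlled by the pre-set C2, whose aryl group sits pseudo-equatorial with the CH2OTi group on the radical carbon trans to it, and C4 is controlled by the cis preference of 1-substituted hex-5-enyl radicals, which places the alkene arm (the future arylmethyl group) cis to CH2OTi, so 2,3-trans-3,4-cis, that is (2S,3R,4R), is expected. The step needs ring closure to outrun capture of the first radical by trivalent titanium (which would lead to β-elimination and deoxygenation); the fast addition of a nucleophilic alkyl radical to an electron-rich styrene and slow addition of the reagent at high dilution should secure this.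

**Step 7**
Reactants: 10 [(2S,3R,4R)-4-(4-benzyloxy-3-methoxybenzyl)-2-(3,4-dimethoxyphenyl)oxolan-3-yl]methanol
Product: 11 [(2S,3R,4R)-2-(3,4-dimethoxyphenyl)-4-(4-hydroxy-3-methoxybenzyl)oxolan-3-yl]methanol (target)
Conditions: H2 (1 atm), 10% Pd/C, EtOAc, rt, stopped when 10 is consumed
Reagents that add atoms: none
Why: Hydrogenolysis of the aryl benzyl ether should be much faster under neutral conditions at atmospheric pressure than cleavage of the benzylic C2–O1 bond of the oxolane, so the phenol is released without touching the three stereocentres.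

**Compound list**
1 | 3,4-dimethoxybenzaldehyde (veratraldehyde) | COc1ccc(C=O)cc1OC | starting material
2 | vinylmagnesium bromide | C=C[Mg]Br | starting material
3 | rac-1-(3,4-dimethoxyphenyl)prop-2-en-1-ol | C=CC(O)c1ccc(OC)c(OC)c1 | intermediate
4 | (R)-(3,4-dimethoxyphenyl)[(2S)-oxiran-2-yl]methanol (erythro) | O[C@H](c1ccc(OC)c(OC)c1)[C@@H]1CO1 | intermediate
5 | 4-benzyloxy-3-methoxybenzaldehyde (O-benzylvanillin) | COc1cc(C=O)ccc1OCc1ccccc1 | starting material
6 | rac-1-(4-benzyloxy-3-methoxyphenyl)prop-2-en-1-ol | C=CC(O)c1ccc(OCc2ccccc2)c(OC)c1 | intermediate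
7 | (E)-1-(benzyloxy)-4-(3-bromoprop-1-en-1-yl)-2-methoxybenzene | COc1cc(/C=C/CBr)ccc1OCc1ccccc1 | intermediate
8 | (2S)-2-[(R)-{[(2E)-3-(4-benzyloxy-3-methoxyphenyl)prop-2-en-1-yl]oxy}(3,4-dimethoxyphenyl)methyl]oxirane | COc1cc(/C=C/CO[C@H](c2ccc(OC)c(OC)c2)[C@@H]2CO2)ccc1OCc1ccccc1 | intermediate
9 | titanium-bound cyclised adduct: Cp2Ti(Cl) alkoxide (tetravalent titanium) of the C3 hydroxymethyl group of 10, with a second Cp2Ti(Cl) unit on the benzylic carbon of the C4 arylmethyl group (configuration at that carbon undefined; cyclopentadienyl rings drawn σ-bonded) | COc1cc(C([C@H]2CO[C@H](c3ccc(OC)c(OC)c3)[C@H]2CO[Ti](Cl)(C2C=CC=C2)C2C=CC=C2)[Ti](Cl)(C2C=CC=C2)C2C=CC=C2)ccc1OCc1ccccc1 | intermediate (not isolated)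
10 | [(2S,3R,4R)-4-(4-benzyloxy-3-methoxybenzyl)-2-(3,4-dimethoxyphenyl)oxolan-3-yl]methanol | COc1cc(C[C@H]2CO[C@H](c3ccc(OC)c(OC)c3)[C@H]2CO)ccc1OCc1ccccc1 | intermediate
11 | [(2S,3R,4R)-2-(3,4-dimethoxyphenyl)-4-(4-hydroxy-3-methoxybenzyl)oxolan-3-yl]methanol | COc1cc(C[C@H]2CO[C@H](c3ccc(OC)c(OC)c3)[C@H]2CO)ccc1O | target

**Step count**
Total: 7 steps. Longest linear sequence: 5 steps (steps 1, 2, 5, 6, 7 from veratraldehyde; equally steps 3, 4, 5, 6, 7 from O-benzylvanillin).

**Steps most likely to fail**

Step 6. What may go wrong: weak facial control at C4 in the radical closure, so that the 3,4-trans epimer forms alongside; or capture of the β-titanoxy radical by a second trivalent titanium before ring closure, followed by β-elimination to the deoxygenated allyl ether. The fallback sets out from 4 and returns at 11. Compound 4 is O-alkylated with propargyl bromide (NaH, THF/DMF, −20 to 0 °C) to (2S)-2-[(R)-(3,4-dimethoxyphenyl)(prop-2-yn-1-yloxy)methyl]oxirane F1. Sonogashira coupling of F1 with purchased 1-(benzyloxy)-4-iodo-2-methoxybenzene (COc1cc(I)ccc1OCc1ccccc1; PdCl2(PPh3)2, CuI, Et3N, rt) should give the aryl propargyl ether (2S)-2-[(R)-{[3-(4-benzyloxy-3-methoxyphenyl)prop-2-yn-1-yl]oxy}(3,4-dimethoxyphenyl)methyl]oxirane F2. Cp2TiCl (from Cp2TiCl2 and Zn, THF, rt) then opens the oxirane in the same way, but the radical closes 5-exo-dig onto the alkyne and the vinyl radical takes hydrogen from THF, giving the titanium alkoxide of the benzylidene oxolane F3; 1 M HCl releases [(2S,3R)-4-(4-benzyloxy-3-methoxybenzylidene)-2-(3,4-dimethoxyphenyl)oxolan-3-yl]methanol F4 (C2 and C3 trans; alkene geometry of no consequence). Hydrogenation of F4 (H2, 10% Pd/C, EtOAc) should add hydrogen to C4 from the face opposite the neighbouring C3 hydroxymethyl group, placing the arylmethyl group cis to it, and cleave the benzyl ether in the same operation, giving 11.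

Step 5. What may go wrong: Payne migration of the epoxy alkoxide, or loss of the ionisable, electron-rich cinnamyl bromide 7 by elimination, SN2' attack or self-condensation before O-alkylation is complete. The fallback sets out from 4 and 5 and returns at 8. The ether bond is made with allyl bromide, which is stable and can be used in large excess (NaH, THF/DMF, −20 °C), giving (2S)-2-[(R)-(3,4-dimethoxyphenyl)(prop-2-en-1-yloxy)methyl]oxirane F5. Aldehyde 5 is converted by Wittig methylenation (Ph3PCH3Br, KOtBu, THF, 0 °C) into 1-(benzyloxy)-4-ethenyl-2-methoxybenzene F6. Olefin cross-metathesis of F5 with excess F6 (second-generation Grubbs catalyst, CH2Cl2, 40 °C) should then give the E cinnamyl ether 8 with loss of ethene.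

Step 2. What may go wrong: too small a rate difference between the enantiomers of the electron-rich aryl vinyl carbinol on the titanium tartrate catalyst, so that the epoxy alcohol is formed with low enantiomeric purity. The fallback sets out from 3 and returns at 4. Lipase-catalysed acylative resolution of 3 (immobilised Candida antarctica lipase B, vinyl acetate, MTBE, rt; the usual preference of this enzyme for the carbinol enantiomer with aryl as the large and vinyl as the medium group) should acetylate the (R)-enantiomer to (R)-1-(3,4-dimethoxyphenyl)prop-2-en-1-yl acetate F7 and leave (S)-1-(3,4-dimethoxyphenyl)prop-2-en-1-ol F8. F8 is separated and epoxidised on its own to full conversion (Ti(OiPr)4, D-(−)-diisopropyl tartrate, tBuOOH, 4 Å MS, CH2Cl2, −20 °C; matched pair, erythro) to give 4.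

**Further compounds**
F1 | step 6 | (2S)-2-[(R)-(3,4-dimethoxyphenyl)(prop-2-yn-1-yloxy)methyl]oxirane | C#CCO[C@H](c1ccc(OC)c(OC)c1)[C@@H]1CO1
F2 | step 6 | (2S)-2-[(R)-{[3-(4-benzyloxy-3-methoxyphenyl)prop-2-yn-1-yl]oxy}(3,4-dimethoxyphenyl)methyl]oxirane | COc1cc(C#CCO[C@H](c2ccc(OC)c(OC)c2)[C@@H]2CO2)ccc1OCc1ccccc1
F3 | step 6 | Cp2Ti(Cl) alkoxide (tetravalent titanium) of F4, not isolated (cyclopentadienyl rings drawn σ-bonded; alkene geometry undefined) | COc1cc(C=C2CO[C@H](c3ccc(OC)c(OC)c3)[C@H]2CO[Ti](Cl)(C2C=CC=C2)C2C=CC=C2)ccc1OCc1ccccc1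
F4 | step 6 | [(2S,3R)-4-(4-benzyloxy-3-methoxybenzylidene)-2-(3,4-dimethoxyphenyl)oxolan-3-yl]methanol (alkene geometry undefined) | COc1cc(C=C2CO[C@H](c3ccc(OC)c(OC)c3)[C@H]2CO)ccc1OCc1ccccc1
F5 | step 5 | (2S)-2-[(R)-(3,4-dimethoxyphenyl)(prop-2-en-1-yloxy)methyl]oxirane | C=CCO[C@H](c1ccc(OC)c(OC)c1)[C@@H]1CO1
F6 | step 5 | 1-(benzyloxy)-4-ethenyl-2-methoxybenzene | C=Cc1ccc(OCc2ccccc2)c(OC)c1
F7 | step 2 | (R)-1-(3,4-dimethoxyphenyl)prop-2-en-1-yl acetate | C=C[C@@H](OC(C)=O)c1ccc(OC)c(OC)c1
F8 | step 2 | (S)-1-(3,4-dimethoxyphenyl)prop-2-en-1-ol | C=C[C@H](O)c1ccc(OC)c(OC)c1
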